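**Plan**

1. Numbering (labdane type): ring A = C1–C2–C3–C4–C5–C10. C4 bears the geminal methyls, C5 the chain C6–C7–C8(=O)–C17, C10 the methyl C20 and the keto chain C9(=O), C11–C15 that ends in the glyceride.
2. Retrosynthesis: the glyceride C–O bonds are cut first. Three helpers are then written back (C20 methyl ⇐ formyl, C9 ketone ⇐ silyl-protected carbinol, one C4 methyl ⇐ C3=C4 alkene). The resulting cyclohexene is cut at C1–C2 and C5–C10 (retro-Diels–Alder) into an (E)-3-methyl-1,3-diene (C2–C8, C17) and a 2-substituted acrolein (C1, C10, C20, C9, C11–C15), itself cut at C9–C10.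
3. Forward: diene from 6-methylhept-5-en-2-one, dienophile from (R)-citronellic acid, one enantioselective [4+2] cycloaddition that closes the only carbocycle and joins every skeletal carbon but one C4 methyl, then removal of the helpers, and esterification with the glycerol unit last.
4. Enabling feature: in ring A the tertiary C5 and the quaternary C10 are vicinal and C10 carries a carbonyl-level carbon, so with C4 written as an sp2 carbon of a C3=C4 bond the ring is a Diels–Alder retron. Because the acyl carbon C9 is trans to C6 in the target, the endo carbonyl of the cycloaddition must be the future C20; hence formyl at C10 and C9 kept as a bulky carbinol ether.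
5. Stereochemistry: C13 from (R)-citronellic acid, the glycerol centre from (R)-3-(benzyloxy)propane-1,2-diol, C5 and C10 from the catalyst-controlled endo cycloaddition to the (E)-diene. The C9 carbinol epimers converge on oxidation.

Key step: step 10

Assumption: the (S)-oxazaborolidine of step 10 is taken to be the antipode that leaves open the Si face of C10 in the boron-bound aldehyde (the spatial face by which it would turn 2-methylacrolein and cyclopentadiene into the (2S)-aldehyde); should the sense be opposite, the (R)-oxazaborolidine is used with no other change.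

**Route**

Step 1
Reactants: 1 6-methylhept-5-en-2-one
Product: 2 2-methyl-2-(4-methylpent-3-en-1-yl)-1,3-dioxolane
Conditions: ethylene glycol, p-TsOH (cat.), toluene, reflux, azeotropic removal of water
Reagents that add atoms: ethylene glycol, OCCO
Why: Acid-catalysed ketalisation protects the future C8 ketone as a dioxolane that should survive the oxidations, the ylide and the Lewis acid; no stereocentre is formed.

Step 2
Reactants: 2 2-methyl-2-(4-methylpent-3-en-1-yl)-1,3-dioxolane
Product: 3 (2E)-2-methyl-5-(2-methyl-1,3-dioxolan-2-yl)pent-2-en-1-ol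
Conditions: SeO2 (cat.), t-BuOOH, salicylic acid (cat.), CH2Cl2, rt
Reagents that add atoms: tert-butyl hydroperoxide, CC(C)(C)OO
Why: Selenium dioxide allylic oxidation (ene reaction then [2,3]-sigmatropic shift, Riley oxidation) attacks the methyl group trans to the chain of a trisubstituted alkene, so the (E) geometry of the future C4=C5 bond is set here.

Step 3
Reactants: 3 (2E)-2-methyl-5-(2-methyl-1,3-dioxolan-2-yl)pent-2-en-1-ol
Product: 4 (2E)-2-methyl-5-(2-methyl-1,3-dioxolan-2-yl)pent-2-enal
Conditions: MnO2, CH2Cl2, rt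
Reagents that add atoms: none
Why: MnO2 oxidises the allylic alcohol chemoselectively to the (E)-enal without isomerising the alkene.

Step 4
Reactants: 4 (2E)-2-methyl-5-(2-methyl-1,3-dioxolan-2-yl)pent-2-enal
Product: 5 2-methyl-2-[(3E)-4-methylhexa-3,5-dien-1-yl]-1,3-dioxolane
Conditions: Ph3PCH3Br, KOt-Bu, THF, 0 °C to rt
Reagents that add atoms: methyltriphenylphosphonium bromide, C[P+](c1ccccc1)(c1ccccc1)c1ccccc1.[Br-]
Why: Wittig methylenation of the enal installs C2 and completes the (E)-3-methyl-1,3-diene with C6 in the outside position needed for the cycloaddition.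

Step 5
Reactants: 6 (3R)-3,7-dimethyloct-6-enoic acid ((R)-citronellic acid)
Product: 7 tert-butyl (3R)-3,7-dimethyloct-6-enoate
Conditions: tert-butyl 2,2,2-trichloroacetimidate, CH2Cl2/cyclohexane, rt
Reagents that add atoms: tert-butyl 2,2,2-trichloroacetimidate, CC(C)(C)OC(=N)C(Cl)(Cl)Cl
Why: O-Alkylation of the acid by the imidate gives the tert-butyl ester under neutral conditions, an ester inert to the organolithium of step 7 and removable by acid in step 14; C13 is untouched.

Step 6
Reactants: 7 tert-butyl (3R)-3,7-dimethyloct-6-enoate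
Product: 9 tert-butyl (3R)-3-methyl-6-oxohexanoate, via ozonide 8 (not isolated)
Conditions: O3, CH2Cl2, −78 °C; then PPh3, −78 °C to rt
Reagents that add atoms: ozone, [O-][O+]=O
Why: Ozonolysis with reductive work-up cleaves the trisubstituted alkene and unmasks C9 as an aldehyde.

Step 7
Reactants: 9 tert-butyl (3R)-3-methyl-6-oxohexanoate, 10 2-bromo-3,3-diethoxyprop-1-ene
Product: 12 tert-butyl (3R,6RS)-7-(diethoxymethyl)-6-hydroxy-3-methyloct-7-enoate, via vinyllithium 11 (not isolated)
Conditions: 10, n-BuLi, THF, −78 °C; then 9, −78 °C; then H2O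
Reagents that add atoms: none
Why: Bromine–lithium exchange gives an α-acrolein anion equivalent whose 1,2-addition to the aldehyde forms the C9–C10 bond in the presence of the tert-butyl ester; C9 forms as a mixture of epimers, which is harmless because C9 becomes a ketone in step 15.

Step 8
Reactants: 12 tert-butyl (3R,6RS)-7-(diethoxymethyl)-6-hydroxy-3-methyloct-7-enoate
Product: 13 tert-butyl (3R,6RS)-6-[(tert-butyldimethylsilyl)oxy]-7-(diethoxymethyl)-3-methyloct-7-enoate
Conditions: TBSCl, imidazole, DMAP (cat.), DMF, rt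
Reagents that add atoms: tert-butyldimethylsilyl chloride, CC(C)(C)[Si](C)(C)Cl
Why: Silylation of the allylic alcohol gives an ether that should withstand the Lewis acid and keeps C9 as a bulky, non-activating carbinol substituent for the cycloaddition.

Step 9
Reactants: 13 tert-butyl (3R,6RS)-6-[(tert-butyldimethylsilyl)oxy]-7-(diethoxymethyl)-3-methyloct-7-enoate
Product: 14 tert-butyl (3R,6RS)-6-[(tert-butyldimethylsilyl)oxy]-7-formyl-3-methyloct-7-enoate
Conditions: oxalic acid (10% aq.), silica gel, CH2Cl2, rt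
Reagents that add atoms: water, O
Why: Mild acid hydrolysis of the diethyl acetal liberates the 2-substituted acrolein while the silyl ether and the tert-butyl ester survive.

Step 10
Reactants: 14 tert-butyl (3R,6RS)-6-[(tert-butyldimethylsilyl)oxy]-7-formyl-3-methyloct-7-enoate, 5 2-methyl-2-[(3E)-4-methylhexa-3,5-dien-1-yl]-1,3-dioxolane
Product: 15 tert-butyl (3R,6RS)-6-[(tert-butyldimethylsilyl)oxy]-6-{(1S,2R)-1-formyl-3-methyl-2-[2-(2-methyl-1,3-dioxolan-2-yl)ethyl]cyclohex-3-en-1-yl}-3-methylhexanoate (formyl group cis to the C5 side chain)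
Conditions: (S)-3,3-diphenyl-1-(o-tolyl)tetrahydro-1H,3H-pyrrolo[1,2-c][1,3,2]oxazaborole·HN(SO2CF3)2 (20 mol%), CH2Cl2, −78 to −40 °C
Reagents that add atoms: none
Why: Coordination of the formyl group of 14 to the boron of the protonated oxazaborolidine lowers the LUMO of the C1=C10 alkene, and an asynchronous concerted [4π+2π] cycloaddition with the s-cis diene of 5 follows, the C1–C2 bond between the two unsubstituted termini leading and the congested C5–C10 bond lagging; the closest known reaction type is the oxazaborolidinium-catalysed enantioselective Diels–Alder reaction of 2-substituted acroleins with acyclic dienes. Ring A (C1, C2, C3, C4, C5, C10) closes as a suprafacial six-membered cycloaddition that leaves the C3=C4 alkene. C5 is controlled by the (E) geometry of the C4=C5 bond of 5 together with the endo orientation of the formyl group, which places C6 and the formyl carbon C20 cis, and C10 is controlled by the catalyst, which shields the Re face of C10 (CHO > C9 > C1) so that the diene adds to the Si face. The step needs ortho regiochemistry, endo selectivity and one enantiotopic face: the first should be secured by the C5 alkyl terminus (larger HOMO coefficient at C2) and by the preference to join the two CH2 termini first, the second by the branched silyloxyalkyl group at C10, which must sit exo, and the third by the catalyst. Both C9 epimers of 14 should react and they converge when C9 is oxidised. Because an endo carbonyl ends cis to C6, the formyl group serves as precursor of the C20 methyl group, whereas an isopropenyl ketone dienophile would be expected to give the wrong C5/C10 relationship.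

Step 11
Reactants: 15 Diels–Alder adduct (aldehyde)
Product: 16 (E)-4-methylbenzenesulfonylhydrazone of aldehyde 15
Conditions: TsNHNH2, MgSO4, THF, rt
Reagents that add atoms: 4-methylbenzenesulfonohydrazide, Cc1ccc(cc1)S(=O)(=O)NN
Why: Condensation of the hindered aldehyde with tosylhydrazide gives the tosylhydrazone, the first half of the deoxygenation of the formyl helper.

Step 12
Reactants: 16 (E)-4-methylbenzenesulfonylhydrazone of aldehyde 15
Product: 18 tert-butyl (3R,6RS)-6-[(tert-butyldimethylsilyl)oxy]-6-{(1R,2R)-1,3-dimethyl-2-[2-(2-methyl-1,3-dioxolan-2-yl)ethyl]cyclohex-3-en-1-yl}-3-methylhexanoate, via N-boryl hydrazide 17 (not isolated)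
Conditions: catecholborane, CHCl3, 0 °C; then NaOAc·3H2O, 60 °C
Reagents that add atoms: none
Why: Hydroboration of the tosylhydrazone C=N bond and acetate-induced loss of sulfinate and N2 (reductive deoxygenation of a tosylhydrazone) turn the formyl carbon into the C20 methyl group with the C10 configuration unchanged and the remote alkene untouched.

Step 13
Reactants: 18 C20-methyl cyclohexene
Product: 20 tert-butyl (3R,6RS)-6-[(tert-butyldimethylsilyl)oxy]-3-methyl-6-{(1R,2R)-1,3,3-trimethyl-2-[2-(2-methyl-1,3-dioxolan-2-yl)ethyl]cyclohexyl}hexanoate, via alkyl sulfonohydrazide 19 (not isolated)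
Conditions: Fe(acac)3 (30 mol%), PhSiH3, CH2=NNHSO2(n-C8H17), THF/MeOH, rt; then MeOH, 60 °C
Reagents that add atoms: formaldehyde N-(octylsulfonyl)hydrazone, C=NNS(=O)(=O)CCCCCCCC
Why: Metal hydride hydrogen atom transfer places H on C3 and a tertiary radical on C4, which adds to the formaldehyde hydrazone, and heating expels sulfinate and N2 so that the new carbon becomes the second C4 methyl (Markovnikov hydromethylation of an unactivated alkene); no stereocentre results because C4 ends with two methyl groups.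

Step 14
Reactants: 20 gem-dimethyl cyclohexane (tert-butyl ester, silyl ether, dioxolane)
Product: 21 (3R,6RS)-6-hydroxy-3-methyl-6-[(1R,2R)-1,3,3-trimethyl-2-(3-oxobutyl)cyclohexyl]hexanoic acid
Conditions: CF3CO2H/CH2Cl2/H2O, 0 °C to rt
Reagents that add atoms: water, O
Why: Aqueous trifluoroacetic acid should remove the three acid-labile helpers at once (tert-butyl ester by alkyl–oxygen cleavage, silyl ether, dioxolane) to give the hydroxy keto acid.

Step 15
Reactants: 21 hydroxy keto acid
Product: 22 (3R)-3-methyl-6-oxo-6-[(1R,2R)-1,3,3-trimethyl-2-(3-oxobutyl)cyclohexyl]hexanoic acid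
Conditions: Dess–Martin periodinane, CH2Cl2, rt
Reagents that add atoms: none
Why: Dess–Martin oxidation converts the hindered C9 carbinol into the ketone and thereby erases the C9 epimers.

Step 16
Reactants: 22 diketo acid, 23 (2R)-3-(benzyloxy)propane-1,2-diol
Product: 24 (2S)-3-(benzyloxy)-2-hydroxypropyl (3R)-3-methyl-6-oxo-6-[(1R,2R)-1,3,3-trimethyl-2-(3-oxobutyl)cyclohexyl]hexanoate
Conditions: 23 (1.5 equiv), DCC, DMAP (cat.), CH2Cl2, −20 to 0 °C
Reagents that add atoms: none
Why: Steglich esterification at low temperature should acylate the less hindered primary hydroxyl of the diol, whose stereocentre comes from the chiral pool and is not touched.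

Step 17
Reactants: 24 primary monoester with free secondary hydroxyl
Product: 25 (2S)-2-(acetyloxy)-3-(benzyloxy)propyl (3R)-3-methyl-6-oxo-6-[(1R,2R)-1,3,3-trimethyl-2-(3-oxobutyl)cyclohexyl]hexanoate
Conditions: Ac2O, pyridine, DMAP (cat.), CH2Cl2, 0 °C
Reagents that add atoms: acetic anhydride, CC(=O)OC(C)=O
Why: DMAP-catalysed acetylation of the remaining secondary hydroxyl; acyl migration cannot occur because the third oxygen is still benzylated.

Step 18
Reactants: 25 benzyl-protected diacylglycerol
Product: 26 (2S)-2-(acetyloxy)-3-hydroxypropyl (3R)-3-methyl-6-oxo-6-[(1R,2R)-1,3,3-trimethyl-2-(3-oxobutyl)cyclohexyl]hexanoate (CNP0287223.1)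
Conditions: H2 (1 atm), Pd/C, EtOAc, rt; rapid chromatography on boric acid-treated silica
Reagents that add atoms: none
Why: Hydrogenolysis of the benzyl ether under neutral conditions should free the primary hydroxyl without reducing the ketones and with the least risk of acetyl migration.

**Compound list**

1 | 6-methylhept-5-en-2-one | CC(=O)CCC=C(C)C | starting material
2 | 2-methyl-2-(4-methylpent-3-en-1-yl)-1,3-dioxolane | CC(C)=CCCC1(C)OCCO1 | intermediate
3 | (2E)-2-methyl-5-(2-methyl-1,3-dioxolan-2-yl)pent-2-en-1-ol | OC/C(C)=C/CCC1(C)OCCO1 | intermediate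
4 | (2E)-2-methyl-5-(2-methyl-1,3-dioxolan-2-yl)pent-2-enal | O=C/C(C)=C/CCC1(C)OCCO1 | intermediate
5 | 2-methyl-2-[(3E)-4-methylhexa-3,5-dien-1-yl]-1,3-dioxolane | C=C/C(C)=C/CCC1(C)OCCO1 | intermediate
6 | (3R)-3,7-dimethyloct-6-enoic acid ((R)-citronellic acid) | C[C@H](CCC=C(C)C)CC(=O)O | starting material
7 | tert-butyl (3R)-3,7-dimethyloct-6-enoate | C[C@H](CCC=C(C)C)CC(=O)OC(C)(C)C | intermediate
8 | ozonide, tert-butyl (3R)-5-(5,5-dimethyl-1,2,4-trioxolan-3-yl)-3-methylpentanoate | C[C@H](CCC1OOC(C)(C)O1)CC(=O)OC(C)(C)C | intermediate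
9 | tert-butyl (3R)-3-methyl-6-oxohexanoate | O=CCC[C@@H](C)CC(=O)OC(C)(C)C | intermediate
10 | 2-bromo-3,3-diethoxyprop-1-ene | C=C(Br)C(OCC)OCC | starting material
11 | (3,3-diethoxyprop-1-en-2-yl)lithium | [Li]C(=C)C(OCC)OCC | intermediate
12 | tert-butyl (3R,6RS)-7-(diethoxymethyl)-6-hydroxy-3-methyloct-7-enoate (C9 epimers) | C=C(C(OCC)OCC)C(O)CC[C@@H](C)CC(=O)OC(C)(C)C | intermediate
13 | tert-butyl (3R,6RS)-6-[(tert-butyldimethylsilyl)oxy]-7-(diethoxymethyl)-3-methyloct-7-enoate | C=C(C(OCC)OCC)C(O[Si](C)(C)C(C)(C)C)CC[C@@H](C)CC(=O)OC(C)(C)C | intermediate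
14 | tert-butyl (3R,6RS)-6-[(tert-butyldimethylsilyl)oxy]-7-formyl-3-methyloct-7-enoate | C=C(C=O)C(O[Si](C)(C)C(C)(C)C)CC[C@@H](C)CC(=O)OC(C)(C)C | intermediate
15 | tert-butyl (3R,6RS)-6-[(tert-butyldimethylsilyl)oxy]-6-{(1S,2R)-1-formyl-3-methyl-2-[2-(2-methyl-1,3-dioxolan-2-yl)ethyl]cyclohex-3-en-1-yl}-3-methylhexanoate | CC1(OCCO1)CC[C@@H]2C(C)=CCC[C@@]2(C=O)C(O[Si](C)(C)C(C)(C)C)CC[C@@H](C)CC(=O)OC(C)(C)C | intermediate
16 | (E)-4-methylbenzenesulfonylhydrazone of 15 | CC1(OCCO1)CC[C@@H]2C(C)=CCC[C@@]2(/C=N/NS(=O)(=O)c3ccc(C)cc3)C(O[Si](C)(C)C(C)(C)C)CC[C@@H](C)CC(=O)OC(C)(C)C | intermediate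
17 | N-(1,3,2-benzodioxaborol-2-yl) hydrazide from hydroboration of the C=N bond of 16 | CC1(OCCO1)CC[C@@H]2C(C)=CCC[C@@]2(CN(B3Oc4ccccc4O3)NS(=O)(=O)c3ccc(C)cc3)C(O[Si](C)(C)C(C)(C)C)CC[C@@H](C)CC(=O)OC(C)(C)C | intermediate
18 | tert-butyl (3R,6RS)-6-[(tert-butyldimethylsilyl)oxy]-6-{(1R,2R)-1,3-dimethyl-2-[2-(2-methyl-1,3-dioxolan-2-yl)ethyl]cyclohex-3-en-1-yl}-3-methylhexanoate | CC1(OCCO1)CC[C@@H]2C(C)=CCC[C@@]2(C)C(O[Si](C)(C)C(C)(C)C)CC[C@@H](C)CC(=O)OC(C)(C)C | intermediate
19 | N′-alkyl octane-1-sulfonohydrazide at C4 of 18 (C4 epimers) | CC1(OCCO1)CC[C@@H]2C(C)(CNNS(=O)(=O)CCCCCCCC)CCC[C@@]2(C)C(O[Si](C)(C)C(C)(C)C)CC[C@@H](C)CC(=O)OC(C)(C)C | intermediate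
20 | tert-butyl (3R,6RS)-6-[(tert-butyldimethylsilyl)oxy]-3-methyl-6-{(1R,2R)-1,3,3-trimethyl-2-[2-(2-methyl-1,3-dioxolan-2-yl)ethyl]cyclohexyl}hexanoate | CC1(OCCO1)CC[C@@H]2C(C)(C)CCC[C@@]2(C)C(O[Si](C)(C)C(C)(C)C)CC[C@@H](C)CC(=O)OC(C)(C)C | intermediate
21 | (3R,6RS)-6-hydroxy-3-methyl-6-[(1R,2R)-1,3,3-trimethyl-2-(3-oxobutyl)cyclohexyl]hexanoic acid | CC(=O)CC[C@@H]1C(C)(C)CCC[C@@]1(C)C(O)CC[C@@H](C)CC(=O)O | intermediate
22 | (3R)-3-methyl-6-oxo-6-[(1R,2R)-1,3,3-trimethyl-2-(3-oxobutyl)cyclohexyl]hexanoic acid | CC(=O)CC[C@@H]1C(C)(C)CCC[C@@]1(C)C(=O)CC[C@@H](C)CC(=O)O | intermediate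
23 | (2R)-3-(benzyloxy)propane-1,2-diol | OC[C@H](COCc1ccccc1)O | starting material
24 | (2S)-3-(benzyloxy)-2-hydroxypropyl (3R)-3-methyl-6-oxo-6-[(1R,2R)-1,3,3-trimethyl-2-(3-oxobutyl)cyclohexyl]hexanoate | CC(=O)CC[C@@H]1C(C)(C)CCC[C@@]1(C)C(=O)CC[C@@H](C)CC(=O)OC[C@H](COCc2ccccc2)O | intermediate
25 | (2S)-2-(acetyloxy)-3-(benzyloxy)propyl (3R)-3-methyl-6-oxo-6-[(1R,2R)-1,3,3-trimethyl-2-(3-oxobutyl)cyclohexyl]hexanoate | CC(=O)CC[C@@H]1C(C)(C)CCC[C@@]1(C)C(=O)CC[C@@H](C)CC(=O)OC[C@H](COCc2ccccc2)OC(C)=O | intermediate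
26 | (2S)-2-(acetyloxy)-3-hydroxypropyl (3R)-3-methyl-6-oxo-6-[(1R,2R)-1,3,3-trimethyl-2-(3-oxobutyl)cyclohexyl]hexanoate | CC(=O)CC[C@@H]1C(C)(C)CCC[C@@]1(C)C(=O)CC[C@@H](C)CC(=O)OC[C@H](CO)OC(C)=O | target

**Step count**

Total: 18 steps. Longest linear sequence: 14 steps (from 6 through steps 5–18); the diene branch (steps 1–4) joins at step 10.

**Steps most likely to fail**

Step 10. The cycloaddition may lose regiocontrol, because the C4 methyl group of the diene directs the formyl-bearing carbon towards C2 while the C5 alkyl terminus directs it towards C5. Closure of the congested C5–C10 bond may also be so slow that the acid-labile groups decay and catalyst control over the two C9 epimers erodes. The fallback sets out from 4 and returns at 15.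
- MeMgBr addition to 4 gives (3E)-3-methyl-6-(2-methyl-1,3-dioxolan-2-yl)hex-3-en-2-ol F1.
- MnO2 oxidation gives (3E)-3-methyl-6-(2-methyl-1,3-dioxolan-2-yl)hex-3-en-2-one F2.
- i-Pr3SiOTf/Et3N gives triisopropyl{[(3E)-3-methyl-6-(2-methyl-1,3-dioxolan-2-yl)hexa-1,3-dien-2-yl]oxy}silane F3, in which the C3 oxygen substituent and the C5 alkyl group direct in the same sense and raise the HOMO.
- Cycloaddition of F3 with 14 under the conditions of step 10 (or with Me2AlCl) should give the C3-silyloxy analogue of 15 F4.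
- CsF and PhNTf2 convert its silyl enol ether into the C3 enol triflate of 15 F5.
- Pd(OAc)2/PPh3 with HCO2H and Bu3N replaces the triflate by hydrogen, which gives 15.

Step 13. The tertiary C4 radical, hemmed in by C5 and the quaternary C10, may take up a second hydrogen atom faster than it adds to the hydrazone, which would give the C4–H compound instead of the quaternary carbon. The fallback sets out from 18 and returns at 20.
- Simmons–Smith cyclopropanation (Et2Zn, CH2I2, CH2Cl2) gives the C3–C4 cyclopropane (bicyclo[4.1.0]heptane) derived from 18 F6.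
- Hydrogenolysis (H2, PtO2, AcOH) cleaves the least hindered cyclopropane bond (C3–CH2), so that the added carbon becomes the second C4 methyl group; this gives 20.

Step 16. The acylation may discriminate too little between the primary and the secondary hydroxyl of 23, so that 2-acyl and diacyl material forms and acyl groups migrate during purification. The fallback sets out from 22 and returns at 24.
- Cs2CO3 converts 22 into caesium (3R)-3-methyl-6-oxo-6-[(1R,2R)-1,3,3-trimethyl-2-(3-oxobutyl)cyclohexyl]hexanoate F7.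
- F7 opens commercially available (R)-2-[(benzyloxy)methyl]oxirane (C1[C@H](COCc2ccccc2)O1) at its unsubstituted ring carbon in DMF at 50 °C. The SN2 step itself places the ester oxygen on the primary carbon and the secondary hydroxyl is formed free, which gives 24.

Further compounds
F1 | step 10 | (3E)-3-methyl-6-(2-methyl-1,3-dioxolan-2-yl)hex-3-en-2-ol | CC(O)/C(C)=C/CCC1(C)OCCO1
F2 | step 10 | (3E)-3-methyl-6-(2-methyl-1,3-dioxolan-2-yl)hex-3-en-2-one | CC(=O)/C(C)=C/CCC1(C)OCCO1
F3 | step 10 | triisopropyl{[(3E)-3-methyl-6-(2-methyl-1,3-dioxolan-2-yl)hexa-1,3-dien-2-yl]oxy}silane | C=C(O[Si](C(C)C)(C(C)C)C(C)C)/C(C)=C/CCC1(C)OCCO1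
F4 | step 10 | C3-silyloxy analogue of 15 | CC1(OCCO1)CC[C@@H]2C(C)=C(O[Si](C(C)C)(C(C)C)C(C)C)CC[C@@]2(C=O)C(O[Si](C)(C)C(C)(C)C)CC[C@@H](C)CC(=O)OC(C)(C)C
F5 | step 10 | C3 enol triflate of 15 | CC1(OCCO1)CC[C@@H]2C(C)=C(OS(=O)(=O)C(F)(F)F)CC[C@@]2(C=O)C(O[Si](C)(C)C(C)(C)C)CC[C@@H](C)CC(=O)OC(C)(C)C
F6 | step 13 | C3–C4 cyclopropane (bicyclo[4.1.0]heptane) derived from 18 | CC1(OCCO1)CC[C@@H]2C3(C)CC3CC[C@@]2(C)C(O[Si](C)(C)C(C)(C)C)CC[C@@H](C)CC(=O)OC(C)(C)C
F7 | step 16 | caesium (3R)-3-methyl-6-oxo-6-[(1R,2R)-1,3,3-trimethyl-2-(3-oxobutyl)cyclohexyl]hexanoate | CC(=O)CC[C@@H]1C(C)(C)CCC[C@@]1(C)C(=O)CC[C@@H](C)CC(=O)[O-].[Cs+]
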